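**Strategy.** Ring B carries oxygen at C6 and C8 (labdane numbering), 1,3 to each other across C7 and 1,5 across C5–C10–C9. This marks it as a Hagemann-type cyclohexenone made by [3+3] union of an acetonyl unit (C5–C6–C7) with an alkylidene acetoacetate (C10–C9–C8). An acyclic keto alkylidene acetoacetate, built on the C4 quaternary stereocentre set by asymmetric conjugate addition and unmasked by cleaving a cyclohexene ring, is closed by acid: Michael addition (C5–C10) forms ring A and the angular quaternary C10, aldol condensation (C7–C8) forms ring B. Epoxidation, SmI2 reduction and a B-alkyl Suzuki coupling with a butenolide vinyl iodide complete the target.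

Key step: step 8

Remark: ring positions follow labdane numbering (C1–C10 decalin, C11 on C9, C17 = methyl on C8, C18 = 4α-CH2O, C19 = 4β-CH3, C20 = 10β-CH3); α is the face of H-5, β the face of the C10 methyl; "pentanorlabdane" means the labdane core without C12–C16.

Step 1
Reactants: 1 3-ethoxycyclohex-2-en-1-one; 2 allylmagnesium bromide
Product: 4 3-allylcyclohex-2-en-1-one, via tertiary allylic alcohol 3 (not isolated)
Conditions: THF, 0 °C; then 1 M HCl, 0 °C
Reagents that add atoms: water (O)
Why: Stork–Danheiser alkylative carbonyl transposition: the Grignard reagent adds 1,2 to the vinylogous ester and aqueous acid hydrolyses the enol ether with loss of water to give the 3-substituted enone; no stereocentre is formed.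

Step 2
Reactants: 4 3-allylcyclohex-2-en-1-one
Product: 6 {[(3R)-3-allyl-3-methylcyclohex-1-en-1-yl]oxy}trimethylsilane, via dimethylaluminium enolate 5 (not isolated)
Conditions: Me3Al, Cu(O2CC4H3S) (copper thiophene-2-carboxylate, 2 mol %), chiral biphenol-derived phosphoramidite ligand (the enantiomer that delivers the 3R adduct, 4 mol %), Et2O, −30 °C; then Me3SiOTf, −30 °C to 0 °C
Reagents that add atoms: trimethylaluminium (C[Al](C)C); trimethylsilyl trifluoromethanesulfonate (C[Si](C)(C)OS(=O)(=O)C(F)(F)F)
Why: Copper-catalysed asymmetric conjugate addition of Me3Al to a 3-substituted cyclohexenone creates the quaternary centre (future C4) under ligand control, and silylation of the aluminium enolate fixes the enol ether regiospecifically on the side of the new quaternary carbon.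

Step 3
Reactants: 6 {[(3R)-3-allyl-3-methylcyclohex-1-en-1-yl]oxy}trimethylsilane
Product: 8 (5R)-5-(hydroxymethyl)-5-methyloct-7-enoic acid, via aldehyde acid 7 (not isolated)
Conditions: O3 (1.0 equiv, dosed), CH2Cl2/MeOH, −78 °C; then NaBH4, −78 °C to rt; aqueous acid work-up
Reagents that add atoms: ozone ([O-][O+]=O)
Why: Ozonolysis of the electron-rich silyl enol ether, which should react far faster than the monosubstituted alkene when ozone is dosed to one equivalent, cleaves the ring into the carboxylic acid (future C10) and the neopentyl aldehyde, which NaBH4 reduces in the same flask to the alcohol (future C18) without touching the stereocentre.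

Step 4
Reactants: 8 (5R)-5-(hydroxymethyl)-5-methyloct-7-enoic acid
Product: 9 (6R)-6-(hydroxymethyl)-6-methylnon-8-en-2-one
Conditions: MeLi (3.3 equiv), Et2O, 0 °C to rt; inverse quench into aq. NH4Cl
Reagents that add atoms: methyllithium ([Li]C)
Why: Addition of methyllithium to the lithium carboxylate gives a geminal dialkoxide that resists further addition and releases the methyl ketone on work-up (carboxylic acid to methyl ketone synthesis).

Step 5
Reactants: 9 (6R)-6-(hydroxymethyl)-6-methylnon-8-en-2-one
Product: 10 (6R)-6-{[tert-butyl(diphenyl)silyl]oxymethyl}-6-methylnon-8-en-2-one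
Conditions: TBDPSCl, imidazole, DMF, rt
Reagents that add atoms: tert-butyl(chloro)diphenylsilane (CC(C)(C)[Si](Cl)(c1ccccc1)c1ccccc1)
Why: Standard silylation of the primary alcohol; the bulky, non-coordinating TBDPS ether blocks hemiketal formation with the later C6 ketone and is the large group that biases the C4 centre in step 8.

Step 6
Reactants: 10 (6R)-6-{[tert-butyl(diphenyl)silyl]oxymethyl}-6-methylnon-8-en-2-one; 11 methyl acetoacetate
Product: 12 methyl (7R)-2-acetyl-7-{[tert-butyl(diphenyl)silyl]oxymethyl}-3,7-dimethyldeca-2,9-dienoate (E/Z mixture)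
Conditions: TiCl4, pyridine, THF, 0 °C to rt
Reagents that add atoms: none
Why: Lehnert-type Knoevenagel condensation (TiCl4, pyridine) of the methyl ketone with the β-keto ester gives the tetrasubstituted alkylidene acetoacetate; the alkene geometry is irrelevant because C9 becomes sp3 and epimerisable.

Step 7
Reactants: 12 methyl (7R)-2-acetyl-7-{[tert-butyl(diphenyl)silyl]oxymethyl}-3,7-dimethyldeca-2,9-dienoate
Product: 13 methyl (7R)-2-acetyl-7-{[tert-butyl(diphenyl)silyl]oxymethyl}-3,7-dimethyl-9-oxodec-2-enoate (E/Z mixture)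
Conditions: PdCl2 (10 mol %), CuCl, O2 (1 atm), DMF/H2O, rt
Reagents that add atoms: water (O)
Why: Tsuji–Wacker oxidation converts the terminal alkene to the methyl ketone by Markovnikov hydroxypalladation, while the electron-poor tetrasubstituted alkene is inert.

Step 8
Reactants: 13 methyl (7R)-2-acetyl-7-{[tert-butyl(diphenyl)silyl]oxymethyl}-3,7-dimethyl-9-oxodec-2-enoate
Product: 16 methyl 18-silyloxy-6-oxo-12,13,14,15,16-pentanorlabd-7-en-11-oate, via Michael adduct 14 (not isolated), via aldol adduct 15 (not isolated)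
Conditions: TsOH·H2O (0.2 equiv), toluene, 110 °C, Dean–Stark
Reagents that add atoms: none
Why: Under acid the more substituted enol of the C6 ketone adds to C10 of the protonated alkylidene acetoacetate (Michael step) and the C7 enol of the same ketone then attacks the C8 ketone, after which water is lost to the conjugated enone; the closest known reaction type is the Hagemann/Robinson-type Michael–aldol annulation of ketones with alkylidene acetoacetates under acid. Ring A closes 6-exo-trig at the acceptor (6-enolexo for the enol) and ring B closes by a 6-(enolendo)-exo-trig aldol. C10 is set by the C4 stereocentre through a chair transition state that keeps the bulky C9 arm equatorial and the C10 methyl axial, while at C4 the methyl takes the axial site syn to it and the CH2OTBDPS group the equatorial site, so the two methyls end cis. C5 ends with its acyl bond equatorial (trans ring fusion) and remains epimerisable next to the C6 ketone, so it is under thermodynamic control, and the labile C9 centre is fixed later in step 9. The step needs C5-to-C10 attack in preference to C7-to-C10 and C7-to-C8 aldolisation in preference to C17-to-C6; the first is secured by ring size (six against eight) and the second by the neopentyl-type shielding of the C6 carbonyl together with the lower stability of the alternative enone, whose C6 methyl would clash with the C4 substituents.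

Step 9
Reactants: 16 methyl 18-silyloxy-6-oxo-12,13,14,15,16-pentanorlabd-7-en-11-oate
Product: 17 methyl 18-silyloxy-7α,8α-epoxy-6-oxo-12,13,14,15,16-pentanorlabdan-11-oate
Conditions: t-BuOOH, DBU, CH2Cl2, 0 °C to rt, under N2
Reagents that add atoms: tert-butyl hydroperoxide (CC(C)(C)OO)
Why: Weitz–Scheffer nucleophilic epoxidation: the peroxide anion adds to C8 from the α face, anti to the axial C10 methyl, and because DBU interconverts the C9 epimers through the dienolate while only the 9β-ester epimer has an open α face, the epoxide should form with C7, C8 and C9 fixed together.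

Step 10
Reactants: 17 methyl 18-silyloxy-7α,8α-epoxy-6-oxo-12,13,14,15,16-pentanorlabdan-11-oate
Product: 20 18-silyloxy-12,13,14,15,16-pentanorlabdane-6α,8α,11-triol, via hydroxy ketone 18 (not isolated), via diol ester 19 (not isolated)
Conditions: SmI2 (excess), H2O, Et3N, THF, 0 °C to rt
Reagents that add atoms: none
Why: Electron-transfer reduction with SmI2–H2O–Et3N: the ketyl first cleaves the epoxide C7–O bond to the β-hydroxy ketone (8α-oxygen retained), the ketone is then reduced to the equatorial 6α-alcohol because the axial site at C6 is flanked by the three axial methyl groups at C4, C8 and C10, and the methyl ester is reduced to the primary alcohol.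

Step 11
Reactants: 20 18-silyloxy-12,13,14,15,16-pentanorlabdane-6α,8α,11-triol
Product: 21 18-silyloxy-6α,8α-dihydroxy-12,13,14,15,16-pentanorlabdan-11-al
Conditions: TEMPO (10 mol %), PhI(OAc)2, CH2Cl2, rt
Reagents that add atoms: none
Why: TEMPO/PhI(OAc)2 oxidation is selective for the primary alcohol over the hindered secondary and the tertiary hydroxyl groups and is non-basic, so C9 and the β-hydroxy aldehyde are preserved.

Step 12
Reactants: 21 18-silyloxy-6α,8α-dihydroxy-12,13,14,15,16-pentanorlabdan-11-al
Product: 22 18-silyloxy-13,14,15,16-tetranorlabd-11-ene-6α,8α-diol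
Conditions: Zn, CH2I2, Ti(Oi-Pr)4, THF, rt
Reagents that add atoms: diiodomethane (ICI)
Why: Takai methylenation with the CH2I2–Zn–Ti(Oi-Pr)4 reagent is aldehyde-selective and non-basic, which avoids the retro-aldol cleavage and C9 epimerisation of the β-hydroxy aldehyde that a Wittig ylide could cause.

Step 13
Reactants: 23 methyl (2R)-oxirane-2-carboxylate; 24 1-propynyllithium
Product: 25 methyl (2R)-2-hydroxyhex-4-ynoate
Conditions: BF3·OEt2, THF, −78 °C
Reagents that add atoms: none
Why: Yamaguchi-type alkynylation: the BF3-activated epoxide is opened at its terminal carbon by the alkynyllithium at −78 °C, where the ester is not attacked, and the stereocentre (future butenolide C-5) is untouched.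

Step 14
Reactants: 25 methyl (2R)-2-hydroxyhex-4-ynoate
Product: 27 methyl (2R,4E)-2-hydroxy-5-iodohex-4-enoate, via alkenylzirconocene chloride 26 (not isolated)
Conditions: Cp2Zr(H)Cl (2.5 equiv), THF, rt; then I2, 0 °C
Reagents that add atoms: iodine (II)
Why: Syn hydrozirconation places zirconium on the less hindered, methyl-bearing alkyne carbon and iodinolysis proceeds with retention, which defines the E trisubstituted vinyl iodide.

Step 15
Reactants: 27 methyl (2R,4E)-2-hydroxy-5-iodohex-4-enoate
Product: 29 (3R,5E)-3-hydroxy-6-iodohept-5-en-2-one, via Weinreb amide 28 (not isolated)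
Conditions: MeNH(OMe)·HCl, MeMgBr (excess), THF, −20 °C to 0 °C
Reagents that add atoms: methylmagnesium bromide (C[Mg]Br)
Why: Weinreb ketone synthesis in one flask: the magnesium amide converts the ester to the N-methoxy-N-methylamide, whose chelated tetrahedral adduct with MeMgBr prevents over-addition, and the adjacent magnesium alkoxide suppresses enolisation of the stereocentre.

Step 16
Reactants: 29 (3R,5E)-3-hydroxy-6-iodohept-5-en-2-one
Product: 30 (5R)-5-[(2E)-3-iodobut-2-en-1-yl]-4-methylfuran-2(5H)-one
Conditions: Ph3P=C=C=O, toluene, 90 °C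
Reagents that add atoms: (triphenylphosphoranylidene)ketene (O=C=C=P(c1ccccc1)(c1ccccc1)c1ccccc1)
Why: Bestmann butenolide synthesis: the hydroxyl group adds to the ketenylidene phosphorane and the resulting stabilised ylide closes the ring by intramolecular Wittig reaction with the neighbouring ketone under neutral conditions, leaving the carbinol centre intact.

Step 17
Reactants: 22 18-silyloxy-13,14,15,16-tetranorlabd-11-ene-6α,8α-diol; 30 (5R)-5-[(2E)-3-iodobut-2-en-1-yl]-4-methylfuran-2(5H)-one
Product: 32 18-O-TBDPS ether of the target, via alkylborane 31 (not isolated)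
Conditions: 9-BBN (3.5 equiv), THF, rt; then 30, Pd(dppf)Cl2 (10 mol %), AsPh3, aq. K3PO4, DMF, rt
Reagents that add atoms: none
Why: B-alkyl Suzuki–Miyaura coupling: 9-BBN hydroborates the vinyl group at the terminal carbon and the alkylborane couples with the vinyl iodide with retention of the E geometry, using a mild phosphate base at room temperature to spare the base-sensitive butenolide centre.

Step 18
Reactants: 32 18-O-TBDPS ether of the target
Product: 33 CNP0147582.1 (target)
Conditions: HF·pyridine, pyridine/THF, 0 °C to rt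
Reagents that add atoms: none
Why: Fluoride-induced cleavage of the silyl ether under weakly acidic conditions leaves the butenolide, the trisubstituted alkene and the tertiary alcohol untouched.

**Compound list**

1 | 3-ethoxycyclohex-2-en-1-one | CCOC1=CC(=O)CCC1 | starting material
2 | allylmagnesium bromide | C=CC[Mg]Br | starting material
3 | 1-allyl-3-ethoxycyclohex-2-en-1-ol (racemic; present as its magnesium alkoxide) | C=CCC1(O)C=C(OCC)CCC1 | intermediate
4 | 3-allylcyclohex-2-en-1-one | C=CCC1=CC(=O)CCC1 | intermediate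
5 | dimethylaluminium enolate of (3R)-3-allyl-3-methylcyclohexanone (enolate C1=C2, next to the quaternary carbon) | C=CC[C@@]1(C)CCCC(O[Al](C)C)=C1 | intermediate
6 | {[(3R)-3-allyl-3-methylcyclohex-1-en-1-yl]oxy}trimethylsilane | C=CC[C@@]1(C)CCCC(O[Si](C)(C)C)=C1 | intermediate
7 | (5R)-5-formyl-5-methyloct-7-enoic acid | C=CC[C@](C)(C=O)CCCC(O)=O | intermediate
8 | (5R)-5-(hydroxymethyl)-5-methyloct-7-enoic acid | C=CC[C@](C)(CO)CCCC(O)=O | intermediate
9 | (6R)-6-(hydroxymethyl)-6-methylnon-8-en-2-one | C=CC[C@](C)(CO)CCCC(C)=O | intermediate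
10 | (6R)-6-{[tert-butyl(diphenyl)silyl]oxymethyl}-6-methylnon-8-en-2-one | C=CC[C@](C)(CO[Si](c1ccccc1)(c1ccccc1)C(C)(C)C)CCCC(C)=O | intermediate
11 | methyl acetoacetate | CC(=O)CC(=O)OC | starting material
12 | methyl (7R)-2-acetyl-7-{[tert-butyl(diphenyl)silyl]oxymethyl}-3,7-dimethyldeca-2,9-dienoate (E/Z mixture at C2=C3) | C=CC[C@](C)(CO[Si](c1ccccc1)(c1ccccc1)C(C)(C)C)CCCC(C)=C(C(C)=O)C(=O)OC | intermediate
13 | methyl (7R)-2-acetyl-7-{[tert-butyl(diphenyl)silyl]oxymethyl}-3,7-dimethyl-9-oxodec-2-enoate (E/Z mixture at C2=C3) | CC(=O)C[C@](C)(CO[Si](c1ccccc1)(c1ccccc1)C(C)(C)C)CCCC(C)=C(C(C)=O)C(=O)OC | intermediate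
14 | Michael adduct: methyl 2-{2-acetyl-3-[(tert-butyldiphenylsilyloxy)methyl]-1,3-dimethylcyclohexyl}-3-oxobutanoate (ring A closed; 4α-CH2OSi, 4β-Me, 5α-H with equatorial acetyl, 10β-Me; C9 epimers) | COC(=O)C(C(C)=O)[C@@]1(C)CCC[C@@](C)(CO[Si](c2ccccc2)(c2ccccc2)C(C)(C)C)[C@@H]1C(C)=O | intermediate
15 | aldol adduct: methyl 18-[tert-butyl(diphenyl)silyl]oxy-8-hydroxy-6-oxo-12,13,14,15,16-pentanorlabdan-11-oate (5α-H, 10β-Me; C8 and C9 epimers) | COC(=O)C1[C@@]2(C)CCC[C@@](C)(CO[Si](c3ccccc3)(c3ccccc3)C(C)(C)C)[C@@H]2C(=O)CC1(C)O | intermediate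
16 | methyl 18-[tert-butyl(diphenyl)silyl]oxy-6-oxo-12,13,14,15,16-pentanorlabd-7-en-11-oate (4α-CH2OSi, 4β-Me, 5α-H, 9α-H, 10β-Me) | COC(=O)[C@@H]1[C@@]2(C)CCC[C@@](C)(CO[Si](c3ccccc3)(c3ccccc3)C(C)(C)C)[C@@H]2C(=O)C=C1C | intermediate
17 | methyl 18-[tert-butyl(diphenyl)silyl]oxy-7α,8α-epoxy-6-oxo-12,13,14,15,16-pentanorlabdan-11-oate (5α-H, 9α-H) | COC(=O)[C@@H]1[C@@]2(C)CCC[C@@](C)(CO[Si](c3ccccc3)(c3ccccc3)C(C)(C)C)[C@@H]2C(=O)[C@H]4O[C@@]14C | intermediate
18 | methyl 18-[tert-butyl(diphenyl)silyl]oxy-8α-hydroxy-6-oxo-12,13,14,15,16-pentanorlabdan-11-oate | COC(=O)[C@@H]1[C@@]2(C)CCC[C@@](C)(CO[Si](c3ccccc3)(c3ccccc3)C(C)(C)C)[C@@H]2C(=O)C[C@@]1(C)O | intermediate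
19 | methyl 18-[tert-butyl(diphenyl)silyl]oxy-6α,8α-dihydroxy-12,13,14,15,16-pentanorlabdan-11-oate | COC(=O)[C@@H]1[C@@]2(C)CCC[C@@](C)(CO[Si](c3ccccc3)(c3ccccc3)C(C)(C)C)[C@@H]2[C@@H](O)C[C@@]1(C)O | intermediate
20 | 18-[tert-butyl(diphenyl)silyl]oxy-12,13,14,15,16-pentanorlabdane-6α,8α,11-triol | OC[C@@H]1[C@@]2(C)CCC[C@@](C)(CO[Si](c3ccccc3)(c3ccccc3)C(C)(C)C)[C@@H]2[C@@H](O)C[C@@]1(C)O | intermediate
21 | 18-[tert-butyl(diphenyl)silyl]oxy-6α,8α-dihydroxy-12,13,14,15,16-pentanorlabdan-11-al | O=C[C@@H]1[C@@]2(C)CCC[C@@](C)(CO[Si](c3ccccc3)(c3ccccc3)C(C)(C)C)[C@@H]2[C@@H](O)C[C@@]1(C)O | intermediate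
22 | 18-[tert-butyl(diphenyl)silyl]oxy-13,14,15,16-tetranorlabd-11-ene-6α,8α-diol (vinyl group on C9, β) | C=C[C@@H]1[C@@]2(C)CCC[C@@](C)(CO[Si](c3ccccc3)(c3ccccc3)C(C)(C)C)[C@@H]2[C@@H](O)C[C@@]1(C)O | intermediate
23 | methyl (2R)-oxirane-2-carboxylate (methyl (R)-glycidate) | COC(=O)[C@H]1CO1 | starting material
24 | 1-propynyllithium | CC#C[Li] | starting material
25 | methyl (2R)-2-hydroxyhex-4-ynoate | COC(=O)[C@H](O)CC#CC | intermediate
26 | alkenylzirconocene chloride (Cp2ZrCl on C5 of the hex-4-enoate, cis to H-4) | COC(=O)[C@H](O)C/C=C(\C)[Zr](Cl)(C1C=CC=C1)C1C=CC=C1 | intermediate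
27 | methyl (2R,4E)-2-hydroxy-5-iodohex-4-enoate | COC(=O)[C@H](O)C/C=C(\C)I | intermediate
28 | (2R,4E)-2-hydroxy-5-iodo-N-methoxy-N-methylhex-4-enamide | CON(C)C(=O)[C@H](O)C/C=C(\C)I | intermediate
29 | (3R,5E)-3-hydroxy-6-iodohept-5-en-2-one | CC(=O)[C@H](O)C/C=C(\C)I | intermediate
30 | (5R)-5-[(2E)-3-iodobut-2-en-1-yl]-4-methylfuran-2(5H)-one | CC1=CC(=O)O[C@@H]1C/C=C(\C)I | intermediate
31 | 9-{18-[tert-butyl(diphenyl)silyl]oxy-6α,8α-dihydroxy-13,14,15,16-tetranorlabdan-12-yl}-9-borabicyclo[3.3.1]nonane | B1(C2CCCC1CCC2)CC[C@@H]3[C@@]4(C)CCC[C@@](C)(CO[Si](c5ccccc5)(c5ccccc5)C(C)(C)C)[C@@H]4[C@@H](O)C[C@@]3(C)O | intermediate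
32 | 18-O-tert-butyldiphenylsilyl ether of the target | CC1=CC(=O)O[C@@H]1C/C=C(\C)CC[C@@H]1[C@@]2(C)CCC[C@@](C)(CO[Si](c3ccccc3)(c3ccccc3)C(C)(C)C)[C@@H]2[C@@H](O)C[C@@]1(C)O | intermediate
33 | CNP0147582.1: (5R)-4-methylfuran-2(5H)-one carrying at C5 the (2E)-3-methylpent-2-ene-1,5-diyl chain that ends on C9 (β) of the 6α,8α-dihydroxy-18-hydroxymethyl decalin (5α-H, 9α-H, 10β-Me, 8β-Me) | CC1=CC(=O)O[C@@H]1C/C=C(\C)CC[C@@H]1[C@@]2(C)CCC[C@@](C)(CO)[C@@H]2[C@@H](O)C[C@@]1(C)O | target

**Step count and risks**

Total step count: 18. Longest linear sequence: 14 steps (steps 1–12, 17 and 18); steps 13–16 make the side-chain fragment 30.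

Step 8 is the most likely to fail. The hindered C5 enol may add too slowly to the tetrasubstituted acceptor, leaving deconjugated or retro-Knoevenagel material. Facial selectivity at C10 may also be poor, because the two C4 substituents (methyl and silyloxymethyl) differ only moderately in size. The fallback sets out from ketone 10 and uses the classical dimedone-type annulation, in which an irreversible Claisen step pulls the Michael equilibrium forward. Lehnert condensation of 10 with dimethyl malonate (TiCl4, pyridine) gives the alkylidene malonate F1, and Wacker oxidation gives the keto diester F2. NaOMe in MeOH then effects Michael addition and Claisen ring closure to the 6,8-dione ester F3. O-Triflation (Tf2O, 2,6-lutidine) at the less hindered C8 oxygen gives the vinylogous triflate F4, and Me2CuLi replaces triflate by methyl, returning to the route at 16.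

Step 9 may lose material through oxidation of the dienolate formed by γ-deprotonation at C9. It may also funnel the C9 epimers incompletely or allow attack on the β face. The fallback sets out from 16. Copper-catalysed conjugate borylation (B2pin2, CuCl, NaOt-Bu, MeOH, THF), which should deliver boron to C8 from the α face under nearly neutral conditions, gives the β-boryl ketone F5. Oxidation with NaBO3 (retention at C8) gives the β-hydroxy ketone 18, where the fallback comes back to the route; 18 is then carried through the remaining reductions of step 10.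

Step 17 may fail through base-induced epimerisation of the butenolide C-5 centre during transmetalation, or through slow coupling of the hindered alkylborane. The fallback sets out from 22 and postpones ring closure of the butenolide. Alkylborane 31 is coupled under the same catalyst with the vinyl iodide ester 27 in place of 30, giving the α-hydroxy ester F6. This is converted with MeNH(OMe)·HCl and MeMgBr to the α-hydroxy methyl ketone F7, and Ph3P=C=C=O closes the butenolide to return to the route at 32.

Further compounds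
F1 | step 8 | dimethyl 2-[(6R)-6-{[tert-butyl(diphenyl)silyl]oxymethyl}-6-methylnon-8-en-2-ylidene]malonate | C=CC[C@](C)(CO[Si](c1ccccc1)(c1ccccc1)C(C)(C)C)CCCC(C)=C(C(=O)OC)C(=O)OC
F2 | step 8 | dimethyl 2-[(6R)-6-{[tert-butyl(diphenyl)silyl]oxymethyl}-6-methyl-8-oxononan-2-ylidene]malonate | CC(=O)C[C@](C)(CO[Si](c1ccccc1)(c1ccccc1)C(C)(C)C)CCCC(C)=C(C(=O)OC)C(=O)OC
F3 | step 8 | methyl 18-[tert-butyl(diphenyl)silyl]oxy-6,8-dioxo-12,13,14,15,16,17-hexanorlabdan-11-oate (5α-H, 9α-H, 10β-Me) | COC(=O)[C@@H]1[C@@]2(C)CCC[C@@](C)(CO[Si](c3ccccc3)(c3ccccc3)C(C)(C)C)[C@@H]2C(=O)CC1=O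
F4 | step 8 | methyl 18-[tert-butyl(diphenyl)silyl]oxy-6-oxo-8-(trifluoromethylsulfonyloxy)-12,13,14,15,16,17-hexanorlabd-7-en-11-oate | COC(=O)[C@@H]1[C@@]2(C)CCC[C@@](C)(CO[Si](c3ccccc3)(c3ccccc3)C(C)(C)C)[C@@H]2C(=O)C=C1OS(=O)(=O)C(F)(F)F
F5 | step 9 | methyl 18-[tert-butyl(diphenyl)silyl]oxy-6-oxo-8α-(4,4,5,5-tetramethyl-1,3,2-dioxaborolan-2-yl)-12,13,14,15,16-pentanorlabdan-11-oate | COC(=O)[C@@H]1[C@@]2(C)CCC[C@@](C)(CO[Si](c3ccccc3)(c3ccccc3)C(C)(C)C)[C@@H]2C(=O)C[C@@]1(C)B4OC(C)(C)C(C)(C)O4
F6 | step 17 | methyl (2R,4E)-2-hydroxy-5-methyl-7-{18-[tert-butyl(diphenyl)silyl]oxy-6α,8α-dihydroxy-11,12,13,14,15,16-hexanorlabdan-9β-yl}hept-4-enoate | COC(=O)[C@H](O)C/C=C(\C)CC[C@@H]1[C@@]2(C)CCC[C@@](C)(CO[Si](c3ccccc3)(c3ccccc3)C(C)(C)C)[C@@H]2[C@@H](O)C[C@@]1(C)O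
F7 | step 17 | (3R,5E)-3-hydroxy-6-methyl-8-{18-[tert-butyl(diphenyl)silyl]oxy-6α,8α-dihydroxy-11,12,13,14,15,16-hexanorlabdan-9β-yl}oct-5-en-2-one | CC(=O)[C@H](O)C/C=C(\C)CC[C@@H]1[C@@]2(C)CCC[C@@](C)(CO[Si](c3ccccc3)(c3ccccc3)C(C)(C)C)[C@@H]2[C@@H](O)C[C@@]1(C)O
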